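**Retrosynthetic overview**

1. The target (30) is 2-decaprenyl-6-methoxy-3-methyl-1,4-benzoquinone; the side chain is numbered C1′ (ring-bound CH2) to C40′. No ring is built: ring A is bought as an anisole, carried as a MOM-protected phenol and oxidised to the quinone last, because a quinone would be reduced at the cathode before nickel.
2. The key disconnection is C13′–C14′. C13′ is an unactivated primary sp3 CH2 next to C12′H2, and C14′ is the hydrogen-bearing sp2 end of the E-trisubstituted alkene C14′=C15′(CH3). This CH2–CH=C(CH3) junction lets C13′ come from the carboxyl-bearing carbon of a 4-enoic acid (redox-active ester 14) and C14′ from the iodinated carbon of a syn-methylmetalated terminal alkyne (vinyl iodide 26): two electrophiles joined reductively by nickel electrocatalysis.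
3. Fragment 1 (ring A plus C1′–C13′): ortho-metalation/oxidation of 3-bromo-4-methylanisole, aryl–farnesyl coupling, terminal allylic oxidation and two-carbon extension with an acetate enolate.
4. Fragment 2 (C14′–C40′): farnesyl bromide plus silylpropyne, terminal allylic oxidation, sulfone-mediated head-to-tail union with a second farnesyl unit, then carboalumination/iodination.
5. Order: fragment 1 (steps 1–8), fragment 2 (steps 9–16), union (step 17), phenol release and para-oxidation of ring A (steps 18, 19).

Key step: step 17

Remark on the chemistry: (2E,6E)-farnesyl bromide 6 is assumed to be used as the single geometric isomer, and all polyene intermediates are handled under argon with exclusion of light.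

**Route**

Step 1
Reactants: 1 3-bromo-4-methylanisole
Product: 4 2-bromo-6-methoxy-3-methylphenol, via aryllithium 2 (not isolated), via dimethyl arylboronate 3 (not isolated)
Conditions: LiN(i-Pr)2, THF, −78 °C; B(OMe)3, −78 °C → rt; 30% H2O2, aq NaOH, 0 °C → rt
Reagents that add atoms: lithium diisopropylamide [Li]N(C(C)C)C(C)C (lithium of 2); trimethyl borate COB(OC)OC (boron of 3); hydrogen peroxide OO (hydroxyl oxygen of 4)
Why: The C–H between OMe and Br is the most acidic ring position, so directed ortho-metalation at −78 °C (below the temperature of LiBr loss to the aryne), borylation and oxidative C–B to C–O conversion should place the hydroxyl regiospecifically next to bromine.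

Step 2
Reactants: 4 2-bromo-6-methoxy-3-methylphenol
Product: 5 2-bromo-4-methoxy-3-(methoxymethoxy)-1-methylbenzene
Conditions: MOMCl, i-Pr2NEt, CH2Cl2, 0 °C → rt
Reagents that add atoms: chloromethyl methyl ether COCCl
Why: Standard O-alkylation gives a MOM acetal that tolerates the organolithium, oxidation, enolate and cathodic steps ahead and cannot migrate to carbon at the aryllithium stage as a silyl ether would.

Step 3
Reactants: 5 2-bromo-4-methoxy-3-(methoxymethoxy)-1-methylbenzene; 6 (2E,6E)-farnesyl bromide
Product: 9 2-[(2E,6E)-farnesyl]-4-methoxy-3-(methoxymethoxy)-1-methylbenzene, via aryllithium 7 (not isolated), via arylcopper 8 (not isolated)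
Conditions: n-BuLi, THF, −78 °C; CuBr·SMe2, −78 → −40 °C; then 6, −78 → 0 °C
Reagents that add atoms: n-butyllithium [Li]CCCC (lithium of 7); copper bromide dimethyl sulfide complex [Cu]Br.CSC (copper of 8)
Why: Bromine–lithium exchange, transmetalation to copper and copper-mediated aryl–allyl coupling should give α-attack on the primary allylic bromide (its γ-carbon is fully substituted) with retention of the 2E,6E geometry.

Step 4
Reactants: 9 2-[(2E,6E)-farnesyl]-4-methoxy-3-(methoxymethoxy)-1-methylbenzene
Product: 10 (2E,6E,10E)-12-[3-methoxy-2-(methoxymethoxy)-6-methylphenyl]-2,6,10-trimethyldodeca-2,6,10-trien-1-ol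
Conditions: SeO2 (cat.), t-BuOOH, salicylic acid (cat.), CH2Cl2, 0 °C → rt, partial conversion
Reagents that add atoms: selenium dioxide O=[Se]=O; tert-butyl hydroperoxide CC(C)(C)OO
Why: Riley allylic oxidation (ene reaction, then [2,3]-sigmatropic shift) should attack the least hindered terminal trisubstituted alkene at its E-methyl group, which sets the new C10′=C11′ allylic alcohol with E geometry.

Step 5
Reactants: 10 the terminal allylic alcohol
Product: 11 2-[(2E,6E,10E)-12-bromo-3,7,11-trimethyldodeca-2,6,10-trien-1-yl]-4-methoxy-3-(methoxymethoxy)-1-methylbenzene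
Conditions: CBr4, PPh3, CH2Cl2, 0 °C
Reagents that add atoms: carbon tetrabromide BrC(Br)(Br)Br
Why: The Appel reaction converts the primary allylic alcohol into the bromide under neutral conditions, without allylic transposition and without touching the MOM acetal.

Step 6
Reactants: 11 the terminal allylic bromide
Product: 12 ethyl (4E,8E,12E)-14-[3-methoxy-2-(methoxymethoxy)-6-methylphenyl]-4,8,12-trimethyltetradeca-4,8,12-trienoate
Conditions: LiN(i-Pr)2, EtOAc, THF, −78 °C; CuI; then 11, −78 → −30 °C
Reagents that add atoms: ethyl acetate CCOC(C)=O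
Why: Ester enolate alkylation at the primary allylic carbon (SN2) adds C13′ and the future carboxyl carbon and leaves the E geometry of C10′=C11′ untouched.

Step 7
Reactants: 12 the ethyl ester
Product: 13 (4E,8E,12E)-14-[3-methoxy-2-(methoxymethoxy)-6-methylphenyl]-4,8,12-trimethyltetradeca-4,8,12-trienoic acid
Conditions: LiOH, THF/MeOH/H2O, rt; 1 M HCl work-up at 0 °C
Reagents that add atoms: lithium hydroxide [Li+].[OH-]
Why: Saponification of an unhindered ethyl ester is reliable, and the brief cold acidification is too mild to cleave the MOM acetal or protonate the alkenes.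

Step 8
Reactants: 13 the trienoic acid
Product: 14 1,3-dioxoisoindolin-2-yl (4E,8E,12E)-14-[3-methoxy-2-(methoxymethoxy)-6-methylphenyl]-4,8,12-trimethyltetradeca-4,8,12-trienoate
Conditions: N-hydroxyphthalimide, DIC, DMAP (cat.), CH2Cl2, rt
Reagents that add atoms: N-hydroxyphthalimide O=C1c2ccccc2C(=O)N1O
Why: Carbodiimide (Steglich-type) esterification gives the redox-active ester that serves as the precursor of the C13′ radical.

Step 9
Reactants: 15 1-(trimethylsilyl)propyne; 6 (2E,6E)-farnesyl bromide
Product: 17 trimethyl[(5E,9E)-6,10,14-trimethylpentadeca-5,9,13-trien-1-yn-1-yl]silane, via 3-lithio-1-(trimethylsilyl)propyne 16 (not isolated)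
Conditions: n-BuLi, THF, −78 °C; then 6, −78 °C → rt
Reagents that add atoms: n-butyllithium [Li]CCCC (lithium of 16)
Why: The silyl-blocked propargyllithium alkylates the primary allylic bromide at its α-carbon (SN2) as the propargyl, not the allenyl, isomer, with retention of alkene geometry.

Step 10
Reactants: 17 the silylated trienyne
Product: 18 (2E,6E,10E)-2,6,10-trimethyl-15-(trimethylsilyl)pentadeca-2,6,10-trien-14-yn-1-ol
Conditions: SeO2 (cat.), t-BuOOH, salicylic acid (cat.), CH2Cl2, 0 °C → rt, partial conversion
Reagents that add atoms: selenium dioxide O=[Se]=O; tert-butyl hydroperoxide CC(C)(C)OO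
Why: Riley allylic oxidation should again select the terminal E-methyl group and give the E-configured primary allylic alcohol, while the silylalkyne is inert.

Step 11
Reactants: 18 the terminal allylic alcohol
Product: 19 [(5E,9E,13E)-15-bromo-6,10,14-trimethylpentadeca-5,9,13-trien-1-yn-1-yl]trimethylsilane
Conditions: CBr4, PPh3, CH2Cl2, 0 °C
Reagents that add atoms: carbon tetrabromide BrC(Br)(Br)Br
Why: The Appel reaction gives the primary allylic bromide without allylic transposition.

Step 12
Reactants: 6 (2E,6E)-farnesyl bromide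
Product: 20 (2E,6E)-farnesyl phenyl sulfone
Conditions: PhSO2Na, DMF, rt
Reagents that add atoms: sodium benzenesulfinate [Na+].[O-]S(=O)c1ccccc1
Why: S-alkylation of the sulfinate at the primary allylic carbon (SN2) should give the allylic sulfone with retention of geometry.

Step 13
Reactants: 20 (2E,6E)-farnesyl phenyl sulfone; 19 the silylated allylic bromide
Product: 22 trimethyl[(5E,9E,13E,17E,21E)-6,10,14,18,22,26-hexamethyl-16-(phenylsulfonyl)heptacosa-5,9,13,17,21,25-hexaen-1-yn-1-yl]silane (racemic at C16), via α-lithiosulfone 21 (not isolated)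
Conditions: n-BuLi, THF/DMPU, −78 °C; then 19, −78 → −20 °C
Reagents that add atoms: n-butyllithium [Li]CCCC (lithium of 21)
Why: Sulfone-carbanion alkylation (Biellmann-type head-to-tail prenyl coupling) occurs at the α-carbon of the allylic sulfone anion; the new sp3 stereocentre is formed as a racemate and is removed in step 14.

Step 14
Reactants: 22 the coupled sulfone
Product: 23 trimethyl[(5E,9E,13E,17E,21E)-6,10,14,18,22,26-hexamethylheptacosa-5,9,13,17,21,25-hexaen-1-yn-1-yl]silane
Conditions: PdCl2[Ph2P(CH2)3PPh2] (5 mol %), LiBHEt3, THF, 0 °C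
Reagents that add atoms: none
Why: Palladium-catalysed hydride reduction of the allylic sulfone goes through a π-allylpalladium intermediate that should take hydride at its less substituted terminus, keeping the trisubstituted alkene in place with E geometry.

Step 15
Reactants: 23 the silylated hexaenyne
Product: 24 (5E,9E,13E,17E,21E)-6,10,14,18,22,26-hexamethylheptacosa-5,9,13,17,21,25-hexaen-1-yne
Conditions: K2CO3 (cat.), MeOH/THF, rt
Reagents that add atoms: none
Why: Base-catalysed methanolysis of the alkynyl C–Si bond (protodesilylation) is mild and leaves the skipped polyene untouched.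

Step 16
Reactants: 24 the terminal alkyne
Product: 26 (1E,5E,9E,13E,17E,21E)-1-iodo-2,6,10,14,18,22,26-heptamethylheptacosa-1,5,9,13,17,21,25-heptaene, via alkenyldimethylalane 25 (not isolated)
Conditions: AlMe3, (C5H5)2ZrCl2 (25 mol %), CH2Cl2, 0 °C → rt; then I2, THF, −30 → 0 °C
Reagents that add atoms: trimethylaluminium C[Al](C)C; iodine II
Why: Negishi carboalumination adds methyl and aluminium syn across the terminal alkyne with aluminium on the terminal carbon, and iodinolysis with retention sets the E geometry of the future C14′=C15′ bond; the trisubstituted alkenes do not react.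

Step 17
Reactants: 14 the redox-active ester (fragment 1); 26 the (E)-vinyl iodide (fragment 2)
Product: 27 2-[(2E,6E,10E,14E,18E,22E,26E,30E,34E)-3,7,11,15,19,23,27,31,35,39-decamethyltetraconta-2,6,10,14,18,22,26,30,34,38-decaen-1-yl]-4-methoxy-3-(methoxymethoxy)-1-methylbenzene
Conditions: NiCl2·6H2O (20 mol %), 2,2′-bipyridine (20 mol %), AgNO3 (0.3 equiv), DMF/THF, undivided cell, Mg anode, reticulated vitreous carbon cathode, constant current, rt
Reagents that add atoms: none
Why: Cathodic reduction gives low-valent nickel–bipyridine, which inserts into the C–I bond of 26 with retention, while 14 accepts one electron (from monovalent nickel or at the silver-nanoparticle-coated cathode formed from AgNO3) and fragments to phthalimide anion, CO2 and the primary C13′ radical; radical capture at nickel and reductive elimination from trivalent nickel forge C13′–C14′, with the Mg anode supplying the electrons. The closest known reaction type is the nickel-electrocatalytic decarboxylative alkenylation of N-hydroxyphthalimide esters with alkenyl halides, which has been used to assemble linear polyprenoid chains from 4-enoic acid esters and (E)-trisubstituted alkenyl iodides of this kind. No ring is closed and no stereocentre is created; the E geometry of C14′=C15′ is that of 26 and is carried through because oxidative addition and reductive elimination at an sp2 carbon are stereoretentive. The step needs cross- over homo-coupling between two electrophiles, which is secured by their different activation modes (two-electron insertion for the C(sp2)–I bond, one-electron reductive fragmentation for the ester) and by current-limited radical generation. It also needs the C10′=C11′ geometry to survive the homoallylic C13′ radical, whose 3-exo closure to a cyclopropylcarbinyl radical is slow and reversible in favour of the open form compared with capture by nickel. The nine other trisubstituted alkenes and the aryl methyl and MOM ethers are not reducible at this potential, which is why ring A stays at the phenol oxidation level until after this step.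

Step 18
Reactants: 27 the MOM-protected decaprenyl arene
Product: 29 2-[(all-E)-decaprenyl]-6-methoxy-3-methylphenol, via aryl trimethylsilyl ether 28 (not isolated)
Conditions: Me3SiOTf, 2,2′-bipyridyl (excess), CH2Cl2, 0 °C → rt; then H2O
Reagents that add atoms: trimethylsilyl triflate C[Si](C)(C)OS(=O)(=O)C(F)(F)F (silyl group of 28)
Why: Silyl-triflate/bipyridyl cleavage of an aromatic MOM ether goes through the aryl silyl ether, which water hydrolyses, and the buffered non-protic medium should avoid protonation of the alkenes and chroman formation by the ortho-prenyl phenol.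

Step 19
Reactants: 29 the decaprenyl phenol
Product: 30 2-[(all-E)-decaprenyl]-6-methoxy-3-methyl-1,4-benzoquinone (target)
Conditions: Co(C16H14N2O2) [Co(salen)] (10 mol %), O2 (1 atm), DMF/CH2Cl2, rt
Reagents that add atoms: dioxygen O=O
Why: Cobalt–salen catalysed aerobic phenol oxidation generates the phenoxyl radical, which takes up dioxygen at the only free para position to give the para-quinone, and the isolated trisubstituted alkenes are expected to be inert at room temperature.

**Compound list**

1 | 3-bromo-4-methylanisole | COc1ccc(C)c(Br)c1 | starting material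
2 | (2-bromo-6-methoxy-3-methylphenyl)lithium | COc1ccc(C)c(Br)c1[Li] | intermediate
3 | dimethyl (2-bromo-6-methoxy-3-methylphenyl)boronate | COc1ccc(C)c(Br)c1B(OC)OC | intermediate
4 | 2-bromo-6-methoxy-3-methylphenol | COc1ccc(C)c(Br)c1O | intermediate
5 | 2-bromo-4-methoxy-3-(methoxymethoxy)-1-methylbenzene | COCOc1c(OC)ccc(C)c1Br | intermediate
6 | (2E,6E)-farnesyl bromide | BrC/C=C(\C)CC/C=C(\C)CCC=C(C)C | starting material
7 | [3-methoxy-2-(methoxymethoxy)-6-methylphenyl]lithium | COCOc1c(OC)ccc(C)c1[Li] | intermediate
8 | [3-methoxy-2-(methoxymethoxy)-6-methylphenyl]copper | COCOc1c(OC)ccc(C)c1[Cu] | intermediate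
9 | 2-[(2E,6E)-farnesyl]-4-methoxy-3-(methoxymethoxy)-1-methylbenzene | COCOc1c(OC)ccc(C)c1C/C=C(\C)CC/C=C(\C)CCC=C(C)C | intermediate
10 | (2E,6E,10E)-12-[3-methoxy-2-(methoxymethoxy)-6-methylphenyl]-2,6,10-trimethyldodeca-2,6,10-trien-1-ol | COCOc1c(OC)ccc(C)c1C/C=C(\C)CC/C=C(\C)CC/C=C(\C)CO | intermediate
11 | 2-[(2E,6E,10E)-12-bromo-3,7,11-trimethyldodeca-2,6,10-trien-1-yl]-4-methoxy-3-(methoxymethoxy)-1-methylbenzene | COCOc1c(OC)ccc(C)c1C/C=C(\C)CC/C=C(\C)CC/C=C(\C)CBr | intermediate
12 | ethyl (4E,8E,12E)-14-[3-methoxy-2-(methoxymethoxy)-6-methylphenyl]-4,8,12-trimethyltetradeca-4,8,12-trienoate | COCOc1c(OC)ccc(C)c1C/C=C(\C)CC/C=C(\C)CC/C=C(\C)CCC(=O)OCC | intermediate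
13 | (4E,8E,12E)-14-[3-methoxy-2-(methoxymethoxy)-6-methylphenyl]-4,8,12-trimethyltetradeca-4,8,12-trienoic acid | COCOc1c(OC)ccc(C)c1C/C=C(\C)CC/C=C(\C)CC/C=C(\C)CCC(=O)O | intermediate
14 | N-hydroxyphthalimide ester of acid 13 | COCOc1c(OC)ccc(C)c1C/C=C(\C)CC/C=C(\C)CC/C=C(\C)CCC(=O)ON1C(=O)c2ccccc2C1=O | intermediate
15 | 1-(trimethylsilyl)propyne | CC#C[Si](C)(C)C | starting material
16 | 3-lithio-1-(trimethylsilyl)propyne | [Li]CC#C[Si](C)(C)C | intermediate
17 | trimethyl[(5E,9E)-6,10,14-trimethylpentadeca-5,9,13-trien-1-yn-1-yl]silane | C[Si](C)(C)C#CCC/C=C(\C)CC/C=C(\C)CCC=C(C)C | intermediate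
18 | (2E,6E,10E)-2,6,10-trimethyl-15-(trimethylsilyl)pentadeca-2,6,10-trien-14-yn-1-ol | C[Si](C)(C)C#CCC/C=C(\C)CC/C=C(\C)CC/C=C(\C)CO | intermediate
19 | [(5E,9E,13E)-15-bromo-6,10,14-trimethylpentadeca-5,9,13-trien-1-yn-1-yl]trimethylsilane | C[Si](C)(C)C#CCC/C=C(\C)CC/C=C(\C)CC/C=C(\C)CBr | intermediate
20 | (2E,6E)-farnesyl phenyl sulfone | O=S(=O)(C/C=C(\C)CC/C=C(\C)CCC=C(C)C)c1ccccc1 | intermediate
21 | α-lithio-(2E,6E)-farnesyl phenyl sulfone | [Li]C(/C=C(\C)CC/C=C(\C)CCC=C(C)C)S(=O)(=O)c1ccccc1 | intermediate
22 | trimethyl[(5E,9E,13E,17E,21E)-6,10,14,18,22,26-hexamethyl-16-(phenylsulfonyl)heptacosa-5,9,13,17,21,25-hexaen-1-yn-1-yl]silane, racemic at C16 | C[Si](C)(C)C#CCC/C=C(\C)CC/C=C(\C)CC/C=C(\C)CC(S(=O)(=O)c1ccccc1)/C=C(\C)CC/C=C(\C)CCC=C(C)C | intermediate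
23 | trimethyl[(5E,9E,13E,17E,21E)-6,10,14,18,22,26-hexamethylheptacosa-5,9,13,17,21,25-hexaen-1-yn-1-yl]silane | C[Si](C)(C)C#CCC/C=C(\C)CC/C=C(\C)CC/C=C(\C)CC/C=C(\C)CC/C=C(\C)CCC=C(C)C | intermediate
24 | (5E,9E,13E,17E,21E)-6,10,14,18,22,26-hexamethylheptacosa-5,9,13,17,21,25-hexaen-1-yne | C#CCC/C=C(\C)CC/C=C(\C)CC/C=C(\C)CC/C=C(\C)CC/C=C(\C)CCC=C(C)C | intermediate
25 | dimethyl[(1E,5E,9E,13E,17E,21E)-2,6,10,14,18,22,26-heptamethylheptacosa-1,5,9,13,17,21,25-heptaen-1-yl]alumane | C[Al](C)/C=C(\C)CC/C=C(\C)CC/C=C(\C)CC/C=C(\C)CC/C=C(\C)CC/C=C(\C)CCC=C(C)C | intermediate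
26 | (1E,5E,9E,13E,17E,21E)-1-iodo-2,6,10,14,18,22,26-heptamethylheptacosa-1,5,9,13,17,21,25-heptaene | I/C=C(\C)CC/C=C(\C)CC/C=C(\C)CC/C=C(\C)CC/C=C(\C)CC/C=C(\C)CCC=C(C)C | intermediate
27 | 2-[(all-E)-decaprenyl]-4-methoxy-3-(methoxymethoxy)-1-methylbenzene | COCOc1c(OC)ccc(C)c1C/C=C(\C)CC/C=C(\C)CC/C=C(\C)CC/C=C(\C)CC/C=C(\C)CC/C=C(\C)CC/C=C(\C)CC/C=C(\C)CC/C=C(\C)CCC=C(C)C | intermediate
28 | [2-[(all-E)-decaprenyl]-6-methoxy-3-methylphenoxy]trimethylsilane | C[Si](C)(C)Oc1c(OC)ccc(C)c1C/C=C(\C)CC/C=C(\C)CC/C=C(\C)CC/C=C(\C)CC/C=C(\C)CC/C=C(\C)CC/C=C(\C)CC/C=C(\C)CC/C=C(\C)CCC=C(C)C | intermediate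
29 | 2-[(all-E)-decaprenyl]-6-methoxy-3-methylphenol | Oc1c(OC)ccc(C)c1C/C=C(\C)CC/C=C(\C)CC/C=C(\C)CC/C=C(\C)CC/C=C(\C)CC/C=C(\C)CC/C=C(\C)CC/C=C(\C)CC/C=C(\C)CCC=C(C)C | intermediate
30 | 2-[(all-E)-decaprenyl]-6-methoxy-3-methyl-1,4-benzoquinone | COC1=CC(=O)C(C)=C(C/C=C(\C)CC/C=C(\C)CC/C=C(\C)CC/C=C(\C)CC/C=C(\C)CC/C=C(\C)CC/C=C(\C)CC/C=C(\C)CC/C=C(\C)CCC=C(C)C)C1=O | target

**Step count and risks**

Total step count: 19.
Longest linear sequence: 11 steps (steps 1–8, then 17, 18 and 19).

Steps most likely to fail:

Step 17 (key coupling). What may go wrong: reduction of the redox-active ester to the alkane or hydrodecarboxylation, protodeiodination or homodimerisation at the alkenylnickel stage, poor mass transfer of two very lipophilic partners in DMF, and erosion of the C10′=C11′ geometry through reversible ring closure of the homoallyl radical. Fallback: the same C13′–C14′ bond would be made by a two-electron B-alkyl Suzuki–Miyaura coupling, setting out from alcohol 10 and returning to the route at 27. Oxidation of 10 with MnO2 in CH2Cl2 would give the (2E,6E,10E)-enal F1. Wittig methylenation (Ph3PCH3Br, KN(SiMe3)2, THF) would give the terminal 1,3-diene F2. 9-Borabicyclononane (THF, 0 °C → rt) should hydroborate only the monosubstituted vinyl group and place boron on C13′, giving the B-alkyl-9-borabicyclononane F3, which is not isolated. Coupling of F3 with vinyl iodide 26 (PdCl2[(Ph2PC5H4)2Fe], AsPh3, Cs2CO3, DMF/THF/H2O, rt) would give 27 with retention of the alkene geometry.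

Step 4 (terminal allylic oxidation; step 10 shares the profile). What may go wrong: competing ene attack at the internal alkenes (C4′ and C8′ methylene groups), over-oxidation to the enal and low conversion. Fallback: the C12′–C13′ bond would instead be made by a Johnson–Claisen rearrangement, setting out from 9 and returning at ester 12 (compounds 10 and 11 are bypassed). NBS in THF/H2O at 0 °C should convert the most accessible terminal alkene into the terminal bromohydrin F4, with the alkene expected to react faster than the arene at this temperature. K2CO3 in MeOH would close it to the terminal epoxide F5. Al(O-i-Pr)3 in refluxing toluene would isomerise the epoxide to the secondary allylic alcohol F6, which carries an isopropenyl group. Heating F6 with triethyl orthoacetate and catalytic propionic acid (140 °C) would give 12 through a chair transition state that places the chain equatorial and so sets C10′=C11′ as E.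

Step 14 (desulfonylation). What may go wrong: hydride delivery to the tertiary allyl terminus with transposition of the double bond, syn–anti isomerisation of the π-allylpalladium intermediate with loss of E geometry, and incomplete reduction. Fallback: the allyl–allyl bond would be formed directly without a sulfone, setting out from bromide 19 and returning at 23 (compounds 20–22 are bypassed). Commercial (2E,6E)-farnesyl chloride and activated barium (from BaI2 and lithium biphenylide, THF, −78 °C) would give farnesylbarium chloride F7, which is not isolated. Allylbarium reagents are known to couple with allylic bromides at the α-carbon of both partners with retention of geometry, so addition of 19 at −78 °C should give 23.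

**Further compounds**

F1 | step 17 | (2E,6E,10E)-12-[3-methoxy-2-(methoxymethoxy)-6-methylphenyl]-2,6,10-trimethyldodeca-2,6,10-trienal | COCOc1c(OC)ccc(C)c1C/C=C(\C)CC/C=C(\C)CC/C=C(\C)C=O
F2 | step 17 | 1-methoxy-2-(methoxymethoxy)-4-methyl-3-[(2E,6E,10E)-3,7,11-trimethyltrideca-2,6,10,12-tetraen-1-yl]benzene | COCOc1c(OC)ccc(C)c1C/C=C(\C)CC/C=C(\C)CC/C=C(\C)C=C
F3 | step 17 | 9-[(3E,7E,11E)-13-[3-methoxy-2-(methoxymethoxy)-6-methylphenyl]-3,7,11-trimethyltrideca-3,7,11-trien-1-yl]-9-borabicyclo[3.3.1]nonane | COCOc1c(OC)ccc(C)c1C/C=C(\C)CC/C=C(\C)CC/C=C(\C)CCB1C2CCCC1CCC2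
F4 | step 4 | (6E,10E)-3-bromo-12-[3-methoxy-2-(methoxymethoxy)-6-methylphenyl]-2,6,10-trimethyldodeca-6,10-dien-2-ol (racemic) | COCOc1c(OC)ccc(C)c1C/C=C(\C)CC/C=C(\C)CCC(Br)C(C)(C)O
F5 | step 4 | 3-[(3E,7E)-9-[3-methoxy-2-(methoxymethoxy)-6-methylphenyl]-3,7-dimethylnona-3,7-dien-1-yl]-2,2-dimethyloxirane (racemic) | COCOc1c(OC)ccc(C)c1C/C=C(\C)CC/C=C(\C)CCC1OC1(C)C
F6 | step 4 | (6E,10E)-12-[3-methoxy-2-(methoxymethoxy)-6-methylphenyl]-2,6,10-trimethyldodeca-1,6,10-trien-3-ol (racemic) | COCOc1c(OC)ccc(C)c1C/C=C(\C)CC/C=C(\C)CCC(O)C(C)=C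
F7 | step 14 | (2E,6E)-farnesylbarium chloride | Cl[Ba]C/C=C(\C)CC/C=C(\C)CCC=C(C)C
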